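The starting material has two exits that compete for it. One is first-order and leads through intermediate B to the target; the other takes reagent and leads to intermediate C. The target then shares its material with its isomer.

all flasks: starting material 0.050 M; time 4.0 min
- delta: reagent 0.0600 M
- epsilon: reagent 0.0800 M
- gamma: reagent 0.120 M
- theta: reagent 0.200 M

    starting material ⇌ intermediate A (K1 = 0.74, k1 = 0.023 s⁻¹)
    starting material ⇌ intermediate B (K2 = 40, k2 = 0.031 s⁻¹)
    starting material + reagent → intermediate C (k3 = 1.9 M⁻¹ s⁻¹)
    reagent + intermediate B → target (k4 = 2.2 M⁻¹ s⁻¹)
    reagent + intermediate C → side product (k5 = 0.34 M⁻¹ s⁻¹)
    target ⇌ isomer of the product (K6 = 12, k6 = 0.027 s⁻¹)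
    2 starting material → homo dimer (k7 = 0.0032 M⁻¹ s⁻¹)

- a species is counted by the starting material in it: one homo dimer counts as two
- for a step with 2 of a species take k times the square, and two of it per event
- "hardly changes" means that all values lie within two and a half points (for a concentration: within two and a half percent of the largest)
- run time (delta): 4.0 min

- [target] at the end for delta, epsilon, gamma, theta, in this order
- how the row runs (rises, then falls / falls, then rises / falls all the way / rises all the way / hardly changes)

1. I compared the two exits first. The way to intermediate B runs at 0.031 s⁻¹, whatever the reagent does. The way to intermediate C is pseudo-first-order at 1.9 M⁻¹ s⁻¹ times the reagent. The two run equally at 0.0163 M of reagent. I called this reagent level, first-order constant over second-order constant, the crossover level. The share going to intermediate B is the crossover level over the crossover level plus the reagent. I set intermediate A aside as a store that returns starting material.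

2. My first way froze the reagent at its charge. That gave 7.54% for theta and 21.4% for delta.

3. My second way let the reagent fall, one for each starting material lost by either exit, since the step into intermediate C and the step from intermediate B to target each take one reagent. The amount through intermediate B is then the crossover level times ln(crossover level plus charge, over crossover level plus final reagent). I took the final reagent as the charge less the starting material. That gave 8.58% for theta and 34.7% for delta.

4. In theta the ways stood close. In delta they parted, and the first cheated: it kept the delta reagent at 0.0600 M while it was being drawn down. So I kept the second. It counted no reagent for the step from intermediate C to side product. I left that draw out, and it stayed a gap in this reckoning.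

5. The target's forward half-life towards its isomer, 0.43 min, is short against the 4.0 min run. So I froze the target at 7.69% of the pool. My row, from the second way, was 0.00134 M, 9.19 × 10⁻⁴ M, 5.74 × 10⁻⁴ M and 3.30 × 10⁻⁴ M.

6. The forecast was 0.0014 M, 0.0011 M, 7.000 × 10⁻⁴ M and 4.300 × 10⁻⁴ M, and its shape was "falls all the way". Its numbers stood above mine. It held the run “long enough for the target to relax almost fully”.

7. The simulation gave 0.00139 M, 0.00112 M, 6.32 × 10⁻⁴ M and 3.45 × 10⁻⁴ M. The row falls all the way.

The theta charge stood at 12.3 times the crossover level of 0.0163 M, and theta ended with target and isomer together at 8.79% of the starting material charged, with side product at 91.1%. The delta charge stood at 3.68 times that level, and delta ended with target, isomer and intermediate B together at 35.0% of the starting material charged, with side product at 25.1%.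

(All constants were chosen freely; no experiment stands behind them.)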